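The last time asked for, 2.0 min, lies past the last reading of any run, 90.0 s, so this quick number for the flask has to extrapolate. The hunch that came with the request stands as the forecast in step 4.

| flask | L | Q | remark | time |
|---|---|---|---|---|
| alpha | 5 mM | 1 mM | run made earlier |  |
| gamma | 20 mM | 1 mM | run made earlier |  |
| theta | 10 mM | 2 mM | run made earlier |  |
| flask | 10 mM | 1.0 mM |  | 2.0 min |

| run | time / s | Z / % | L / % |
|---|---|---|---|
| alpha | 15.0 | 5.4 | 87.6 |
| alpha | 30.0 | 9.6 | 77.5 |
| alpha | 40.0 | 11.7 | 71.0 |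
| alpha | 60.0 | 15.8 | 59.7 |
| alpha | 80.0 | 19.8 | 50.5 |
| alpha | 90.0 | 21.4 | 46.1 |
| gamma | 10.0 | 3.4 | 91.7 |
| gamma | 12.0 | 4.1 | 90.1 |
| gamma | 20.0 | 6.6 | 84.6 |
| gamma | 25.0 | 7.7 | 81.0 |
| gamma | 40.0 | 11.7 | 70.4 |
| gamma | 60.0 | 16.2 | 59.6 |
| gamma | 90.0 | 21.8 | 46.5 |
| theta | 10.0 | 6.8 | 89.0 |
| theta | 15.0 | 9.6 | 83.4 |
| theta | 25.0 | 14.7 | 73.9 |
| theta | 50.0 | 26.2 | 54.9 |
| theta | 90.0 | 37.6 | 34.4 |

(readings scatter by 0.3 percentage points)



1. amount of Z in percent of the L charged, at 12 s, 40 s, 80 s and 2.0 min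

1. Alpha and gamma share one c(Q), and their c(L) differ by a factor of 4.00, yet at 90.0 s L stands at 46.1 % and 46.5 %. L therefore falls pseudo-first-order, and the flask, with c(L) between theirs and the same c(Q), should follow the same curve. Together the two runs read 0.00856 /s.

2. The quantity to freeze is the Z share, or selectivity: Z formed per L lost. Alpha and gamma together read 0.402 at 90.0 s, and gamma reads 0.395 at 40.0 s.

3. Z in the flask is then reckoned as the share times the L lost. This reckoning of mine gives 3.92 %, 11.7 %, 19.9 % and 25.8 %.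

4. The forecast, built on “two parallel paths”, says 4 %, 11.8 %, 20.1 % and 26.2 %. At 2.0 min it stands 0.40 percentage points above the reckoning of step 3.

5. The flask gives 3.88 %, 11.5 %, 19.7 % and 25.5 %, and the forecast holds within its margin.

    L → J (k = 2.70 × 10⁻⁴ /s)
    L → D (k = 0.00490 /s)
    L + Q → Q + Z (k = 3.40 /M/s)

At 0.754 min and again at 2.00 min, the flask uses L for D at 1.4 times its rate for Z. Q stands at 100 % of its charge at 2.00 min. Z per L lost in the flask at 2.0 min is 0.397, beside the 0.402 read from alpha and gamma. Q enters the Z step and neither other step, and theta has twice the c(Q) of the flask. Doubling the odds share/(1-share) gives 0.573 for theta, and the theta readings give 0.573 at 90.0 s. At 20.0 min the flask holds L 0 % and Z 39.7 %.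

The earlier runs and the new flask were computed on assumed constants; scatter was added.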